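**Plan**

- Retrosynthetic cuts (quinone numbering: C1=O, C2–Me, C3–H, C4=O, chain on C7; chain carbons C1'–C13' from the ring): the O-acetyl group; the oxygen on C1, added last at the para carbon of a 1-naphthol; the chain bond C2'–C3'; and, in the quinone ring, the C2–C3 bond together with the C1–C8a bond, which leaves a 4-bromobenzoyl sulfoxonium ylide and propyne.
- Feature that allows this: carbonyl C4 sits on C4a, which is para to the chain-bearing C7 of the benzo ring, and C3 is a bare CH. The benzo ring with C4 and C3 is therefore a para-substituted aroyl–CH unit with two identical ortho C–H bonds, and the missing C1–C2(Me) pair has the carbon pattern of propyne.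
- Forward order: the benzo ring is bought; a rhodium-catalysed C–H annulation with propyne closes the second ring as 6-bromo-3-methyl-1-naphthol, which is given a vinyl handle. The chain is built from geraniol (epoxidation, propargylation, epoxide hydrolysis, carboalumination–iodination) and joined by hydroboration/Suzuki coupling; oxygenation to the 1,4-quinone and acetylation finish the route.
- Stereochemistry: C7' and C8' come from Sharpless asymmetric epoxidation of geraniol with D-(−)-diethyl tartrate (2R,3R), followed by acid hydrolysis with inversion at the tertiary carbon (gives 7'R,8'S). The 3'E alkene comes from syn carboalumination of a terminal alkyne and is kept through iodination and coupling.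

Key step: step 2

**Step 1**
Reactants: 1 4-bromobenzoyl chloride; 2 trimethylsulfoxonium iodide
Product: 4 1-(4-bromophenyl)-2-[dimethyl(oxo)-λ6-sulfanylidene]ethan-1-one, via dimethylsulfoxonium methylide 3 (not isolated)
Conditions: 2 (3 equiv), KOtBu (3 equiv), THF, reflux; then 1 (1 equiv), 0 °C → rt
Reagents that add atoms: none
Why: C-acylation of dimethylsulfoxonium methylide by an acid chloride, with a second equivalent of the ylide taking up HCl, is the standard preparation of stabilized β-keto sulfoxonium ylides and leaves the aryl bromide untouched.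

**Step 2**
Reactants: 4 1-(4-bromophenyl)-2-[dimethyl(oxo)-λ6-sulfanylidene]ethan-1-one; 5 propyne
Product: 7 6-bromo-3-methylnaphthalen-1-ol, via 6-bromo-3-methyl-2H-naphthalen-1-one 6 (not isolated)
Conditions: [(C5Me5)Rh(MeCN)3](SbF6)2 (5 mol %), Zn(OTf)2 (30 mol %), propyne (5 equiv, pressure tube), ClCH2CH2Cl, 80 °C
Reagents that add atoms: none
Why: Carbonyl-bound cationic trivalent rhodium cleaves one of the two equivalent ortho C–H bonds of 4 by concerted metalation–deprotonation to a five-membered rhodacycle, and propyne inserts into its Rh–aryl bond with the aryl group going to the unsubstituted alkyne terminus, which makes the aryl–CH bond (later C8a–C1 of the quinone) and leaves rhodium on the methyl-bearing carbon. The ylide carbon then binds rhodium and loses DMSO to give a rhodium carbene, and migratory insertion of the alkenyl group into this carbene makes the C(Me)–CH bond (later C2–C3) and closes the new six-membered carbocycle in a formal [4+2] annulation of the aroyl–CH unit with the alkyne. Protonolysis of the Rh–C bond releases ketone 6, which tautomerizes to the aromatic naphthol 7, and returns trivalent rhodium, so the ylide serves as a traceless directing group and carbene source and no external oxidant is needed. The closest known reaction type is the rhodium-catalysed C–H activation/annulation of aroyl sulfoxonium ylides with alkynes to give 1-naphthols; no stereocenter is formed. The step needs site selectivity, secured by the para-bromo substitution that makes both ortho positions identical, and regioselective insertion, secured by the terminal alkyne, which as in related annulations of 1-alkynes places its substituent on the metal-bound carbon remote from the arene; base-free cationic conditions are chosen to disfavour acetylide formation and alkyne oligomerization. The C–Br bond is inert to trivalent rhodium and, without an oxidant, the naphthol cannot enter a second annulation.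

**Step 3**
Reactants: 7 6-bromo-3-methylnaphthalen-1-ol; 8 2-ethenyl-4,4,5,5-tetramethyl-1,3,2-dioxaborolane
Product: 9 6-ethenyl-3-methylnaphthalen-1-ol
Conditions: Pd(dppf)Cl2 (3 mol %), K2CO3 (3 equiv), 1,4-dioxane/H2O, 80 °C
Reagents that add atoms: none
Why: Suzuki–Miyaura coupling of an aryl bromide with a vinylboronate is routine and tolerates the free naphthol, which is present as its potassium salt.

**Step 4**
Reactants: 10 geraniol
Product: 11 [(2R,3R)-3-methyl-3-(4-methylpent-3-en-1-yl)oxiran-2-yl]methanol
Conditions: Ti(OiPr)4 (5 mol %), D-(−)-diethyl tartrate (6 mol %), t-BuOOH (1.5 equiv), 4 Å molecular sieves, CH2Cl2, −20 °C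
Reagents that add atoms: tert-butyl hydroperoxide CC(C)(C)OO
Why: Sharpless asymmetric epoxidation oxidizes only the allylic-alcohol alkene, and the D-(−)-tartrate–titanium complex delivers oxygen to the face that gives the (2R,3R) epoxide, which fixes the later C7' and, after inversion in step 6, C8'.

**Step 5**
Reactants: 11 [(2R,3R)-3-methyl-3-(4-methylpent-3-en-1-yl)oxiran-2-yl]methanol; 12 trimethyl(prop-1-yn-1-yl)silane
Product: 16 trimethyl{4-[(2R,3R)-3-methyl-3-(4-methylpent-3-en-1-yl)oxiran-2-yl]but-1-yn-1-yl}silane, via lithium alkoxide of the epoxy alcohol 13 (not isolated), via epoxy triflate 14 (not isolated), via 3-(trimethylsilyl)prop-2-ynyllithium 15 (not isolated)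
Conditions: n-BuLi (1.0 equiv), Et2O, −78 °C; Tf2O (1.0 equiv), −78 °C; then 15 [12 (1.5 equiv), n-BuLi (1.4 equiv), THF, −78 → −20 °C], −78 → −30 °C
Reagents that add atoms: none
Why: In situ triflation of the lithium alkoxide followed by SN2 displacement of the primary triflate by the silyl-directed propargylic lithium reagent should form the C5'–C6' bond at low temperature without touching the trisubstituted epoxide or its two stereocenters.

**Step 6**
Reactants: 16 trimethyl{4-[(2R,3R)-3-methyl-3-(4-methylpent-3-en-1-yl)oxiran-2-yl]but-1-yn-1-yl}silane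
Product: 18 (5R,6S)-6,10-dimethylundec-9-en-1-yne-5,6-diol, via C-silyl alkyne diol 17 (not isolated)
Conditions: HClO4 (10 mol %), THF/H2O (3:1), 0 °C → rt; then K2CO3, MeOH, rt
Reagents that add atoms: water O
Why: Acid-catalysed hydrolysis of a trisubstituted epoxide is expected to proceed by attack of water at the tertiary carbon anti to the protonated oxygen, inverting that center to S while the secondary C–O bond (R) is untouched, and basic methanolysis then removes the alkynyl silane.

**Step 7**
Reactants: 18 (5R,6S)-6,10-dimethylundec-9-en-1-yne-5,6-diol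
Product: 20 (1E,5R,6S)-1-iodo-2,6,10-trimethylundeca-1,9-diene-5,6-diol, via alkenyl dimethylalane 19 (not isolated)
Conditions: Me3Al (5 equiv), (C5H5)2ZrCl2 (0.5 equiv), CH2Cl2, 0 °C → rt; then I2 (1.3 equiv), THF, −30 → 0 °C; aq. NaHCO3/potassium sodium tartrate work-up
Reagents that add atoms: trimethylaluminium C[Al](C)C; iodine II
Why: Negishi zirconium-catalysed carboalumination adds methyl and aluminium syn across the terminal alkyne with aluminium on the terminal carbon, and iodinolysis with retention should give the E iodoalkene, the hydroxyl groups being carried as aluminium alkoxides and the trisubstituted alkene being inert.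

**Step 8**
Reactants: 9 6-ethenyl-3-methylnaphthalen-1-ol; 20 (1E,5R,6S)-1-iodo-2,6,10-trimethylundeca-1,9-diene-5,6-diol
Product: 22 6-[(3E,7R,8S)-7,8-dihydroxy-4,8,12-trimethyltrideca-3,11-dien-1-yl]-3-methylnaphthalen-1-ol, via O,C-diborylated naphthol 21 (not isolated)
Conditions: 9 (1.3 equiv), 9-BBN (2.7 equiv), THF, 0 °C → rt; then 20, Pd(dppf)Cl2 (5 mol %), AsPh3 (10 mol %), Cs2CO3 (4 equiv), DMF/H2O, rt
Reagents that add atoms: none
Why: Anti-Markovnikov hydroboration of the vinylarene by 9-BBN (one further equivalent is consumed by the naphthol O–H) followed by B-alkyl Suzuki–Miyaura coupling with the alkenyl iodide should join the fragments at C2'–C3' with retention of the E geometry and without affecting the diol stereocenters.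

**Step 9**
Reactants: 22 6-[(3E,7R,8S)-7,8-dihydroxy-4,8,12-trimethyltrideca-3,11-dien-1-yl]-3-methylnaphthalen-1-ol
Product: 23 7-[(3E,7R,8S)-7,8-dihydroxy-4,8,12-trimethyltrideca-3,11-dien-1-yl]-2-methylnaphthalene-1,4-dione
Conditions: Co(salen) [N,N'-bis(salicylidene)ethylenediamine complex of divalent cobalt] (10 mol %), O2 (1 atm), MeCN, rt
Reagents that add atoms: dioxygen O=O
Why: Cobalt–salen catalysed aerobic oxidation of a 1-naphthol with a free para position places oxygen on the para carbon and gives the 1,4-quinone, under conditions that should leave the isolated alkenes and the diol alone.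

**Step 10**
Reactants: 23 7-[(3E,7R,8S)-7,8-dihydroxy-4,8,12-trimethyltrideca-3,11-dien-1-yl]-2-methylnaphthalene-1,4-dione
Product: 24 chabrolonaphthoquinone B, (3E,7R,8S)-8-hydroxy-4,8,12-trimethyl-1-(7-methyl-5,8-dioxo-5,8-dihydronaphthalen-2-yl)trideca-3,11-dien-7-yl acetate
Conditions: Ac2O (1.5 equiv), pyridine, DMAP (5 mol %), CH2Cl2, 0 °C → rt
Reagents that add atoms: acetic anhydride CC(=O)OC(C)=O
Why: DMAP-catalysed acylation should acetylate the secondary hydroxyl selectively because the tertiary hydroxyl is too hindered, and O-acylation does not touch the C–O bond, so the 7R configuration is retained.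

**Compound list**

1 | 4-bromobenzoyl chloride | O=C(Cl)c1ccc(Br)cc1 | starting material
2 | trimethylsulfoxonium iodide | C[S+](C)(C)=O.[I-] | starting material
3 | dimethylsulfoxonium methylide | C=S(C)(C)=O | intermediate
4 | 1-(4-bromophenyl)-2-[dimethyl(oxo)-λ6-sulfanylidene]ethan-1-one | CS(C)(=O)=CC(=O)c1ccc(Br)cc1 | intermediate
5 | propyne | CC#C | starting material
6 | 6-bromo-3-methyl-2H-naphthalen-1-one | CC1=Cc2cc(Br)ccc2C(=O)C1 | intermediate
7 | 6-bromo-3-methylnaphthalen-1-ol | Cc1cc(O)c2ccc(Br)cc2c1 | intermediate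
8 | 2-ethenyl-4,4,5,5-tetramethyl-1,3,2-dioxaborolane | C=CB1OC(C)(C)C(C)(C)O1 | starting material
9 | 6-ethenyl-3-methylnaphthalen-1-ol | Cc1cc(O)c2ccc(C=C)cc2c1 | intermediate
10 | geraniol, (2E)-3,7-dimethylocta-2,6-dien-1-ol | CC(C)=CCC/C(C)=C/CO | starting material
11 | [(2R,3R)-3-methyl-3-(4-methylpent-3-en-1-yl)oxiran-2-yl]methanol | OC[C@H]1O[C@]1(C)CCC=C(C)C | intermediate
12 | trimethyl(prop-1-yn-1-yl)silane | CC#C[Si](C)(C)C | starting material
13 | lithium [(2R,3R)-3-methyl-3-(4-methylpent-3-en-1-yl)oxiran-2-yl]methanolate | [Li]OC[C@H]1O[C@]1(C)CCC=C(C)C | intermediate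
14 | [(2R,3R)-3-methyl-3-(4-methylpent-3-en-1-yl)oxiran-2-yl]methyl trifluoromethanesulfonate | FC(F)(F)S(=O)(=O)OC[C@H]1O[C@]1(C)CCC=C(C)C | intermediate
15 | [3-(trimethylsilyl)prop-2-yn-1-yl]lithium | [Li]CC#C[Si](C)(C)C | intermediate
16 | trimethyl{4-[(2R,3R)-3-methyl-3-(4-methylpent-3-en-1-yl)oxiran-2-yl]but-1-yn-1-yl}silane | C[Si](C)(C)C#CCC[C@H]1O[C@]1(C)CCC=C(C)C | intermediate
17 | (5R,6S)-6,10-dimethyl-1-(trimethylsilyl)undec-9-en-1-yne-5,6-diol | O[C@H](CCC#C[Si](C)(C)C)[C@@](C)(O)CCC=C(C)C | intermediate
18 | (5R,6S)-6,10-dimethylundec-9-en-1-yne-5,6-diol | O[C@H](CCC#C)[C@@](C)(O)CCC=C(C)C | intermediate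
19 | [(1E,5R,6S)-5,6-bis(dimethylalumanyloxy)-2,6,10-trimethylundeca-1,9-dien-1-yl]dimethylalumane | C[Al](C)O[C@H](CC/C(C)=C/[Al](C)C)[C@@](C)(O[Al](C)C)CCC=C(C)C | intermediate
20 | (1E,5R,6S)-1-iodo-2,6,10-trimethylundeca-1,9-diene-5,6-diol | O[C@H](CC/C(C)=C/I)[C@@](C)(O)CCC=C(C)C | intermediate
21 | 9-{2-[5-(9-borabicyclo[3.3.1]nonan-9-yloxy)-7-methylnaphthalen-2-yl]ethyl}-9-borabicyclo[3.3.1]nonane | Cc1cc(OB2C3CCCC2CCC3)c2ccc(CCB3C4CCCC3CCC4)cc2c1 | intermediate
22 | 6-[(3E,7R,8S)-7,8-dihydroxy-4,8,12-trimethyltrideca-3,11-dien-1-yl]-3-methylnaphthalen-1-ol | O[C@H](CC/C(C)=C/CCc1ccc2c(O)cc(C)cc2c1)[C@@](C)(O)CCC=C(C)C | intermediate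
23 | 7-[(3E,7R,8S)-7,8-dihydroxy-4,8,12-trimethyltrideca-3,11-dien-1-yl]-2-methylnaphthalene-1,4-dione | O[C@H](CC/C(C)=C/CCc1ccc2c(c1)C(=O)C(C)=CC2=O)[C@@](C)(O)CCC=C(C)C | intermediate
24 | chabrolonaphthoquinone B, (3E,7R,8S)-8-hydroxy-4,8,12-trimethyl-1-(7-methyl-5,8-dioxo-5,8-dihydronaphthalen-2-yl)trideca-3,11-dien-7-yl acetate | CC(=O)O[C@H](CC/C(C)=C/CCc1ccc2c(c1)C(=O)C(C)=CC2=O)[C@@](C)(O)CCC=C(C)C | target

**Step count and risks**

Total step count: 10. Longest linear sequence: 7 steps (geraniol 10 to 24 through steps 4, 5, 6, 7, 8, 9 and 10).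

Steps most likely to fail:

1. Step 2. The terminal alkyne may oligomerize or tie up rhodium as an acetylide, or it may insert in the reverse sense and give the 4-methyl isomer. The fallback sets out from 1 and returns to the route at 23.
   - Acid chloride 1 is treated with K2Cr(CO)5 (from Cr(CO)6 and potassium graphite C8K, THF, −78 °C) to give potassium (4-bromobenzoyl)pentacarbonylchromate F1. O-Methylation with Me3OBF4 gives the zerovalent chromium carbene pentacarbonyl[(4-bromophenyl)(methoxy)methylidene]chromium F2.
   - Dötz benzannulation of F2 with propyne 5 (THF, 50 °C) should give the tricarbonylchromium complex of the naphthol F3, from which CO pressure releases 7-bromo-4-methoxy-2-methylnaphthalen-1-ol F4. In this reaction the arene is joined to a carbon monoxide ligand and the alkyne substituent is placed next to the new hydroxyl, so both quinone oxygens are in place with the required 2-methyl/7-bromo pattern.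
   - Vinylation as in step 3 gives 7-ethenyl-4-methoxy-2-methylnaphthalen-1-ol F5. Hydroboration with 9-BBN gives the O,C-diborylated naphthol F6, and coupling with 20 as in step 8 gives 7-[(3E,7R,8S)-7,8-dihydroxy-4,8,12-trimethyltrideca-3,11-dien-1-yl]-4-methoxy-2-methylnaphthalen-1-ol F7.
   - Oxidative demethylation of F7 with PhI(OAc)2 in aqueous MeCN at 0 °C gives 23.

2. Step 5. The epoxy triflate may ionize with epoxide participation before it is substituted, and the ambident propargyl/allenyl anion may attack through its allenyl end. The fallback sets out from 11 and returns at 17, making the C5'–C6' bond by epoxide opening instead of triflate displacement.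
   - Mesylation (MsCl, Et3N, CH2Cl2, −20 °C) gives [(2R,3R)-3-methyl-3-(4-methylpent-3-en-1-yl)oxiran-2-yl]methyl methanesulfonate F8.
   - HClO4 in aqueous THF opens the epoxide at the tertiary carbon with inversion to give (2R,3S)-2,3-dihydroxy-3,7-dimethyloct-6-en-1-yl methanesulfonate F9.
   - K2CO3 in MeOH closes the secondary alkoxide onto the primary carbon to give the terminal epoxide (2S)-6-methyl-2-[(2R)-oxiran-2-yl]hept-5-en-2-ol F10.
   - Opening of F10 at its CH2 terminus with 15 (2.5 equiv, BF3·OEt2, THF, −78 °C) gives 17, which is desilylated as in step 6.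

3. Step 6. Carbocation character at the tertiary carbon may erode the inversion and lower the diastereomeric purity, and a hydride shift may give a ketone. The fallback sets out from 10 and returns at 17; every stereo-defining event in it is an SN2 displacement at a primary or secondary carbon, and no acid opening at the tertiary carbon is used.
   - Sharpless epoxidation of 10 with L-(+)-diethyl tartrate gives the enantiomeric epoxy alcohol [(2S,3S)-3-methyl-3-(4-methylpent-3-en-1-yl)oxiran-2-yl]methanol F11.
   - Payne rearrangement with in situ opening by thiophenolate (PhSH, aq. NaOH, t-BuOH, 70 °C) gives (2S,3S)-3,7-dimethyl-1-(phenylsulfanyl)oct-6-ene-2,3-diol F12. C2 is inverted by intramolecular SN2 attack and the tertiary C3 keeps the configuration set by the epoxidation.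
   - S-Methylation with Me3OBF4 gives [(2S,3S)-2,3-dihydroxy-3,7-dimethyloct-6-en-1-yl](methyl)phenylsulfonium tetrafluoroborate F13.
   - Aqueous NaOH closes F13 to the terminal epoxide (2S)-6-methyl-2-[(2R)-oxiran-2-yl]hept-5-en-2-ol F10, which is opened with 15 as in the fallback for step 5 to give 17.

**Further compounds**

F1 | step 2 | potassium (4-bromobenzoyl)pentacarbonylchromate | [K+].[O-]C(c1ccc(Br)cc1)=[Cr](=C=O)(=C=O)(=C=O)(=C=O)=C=O
F2 | step 2 | pentacarbonyl[(4-bromophenyl)(methoxy)methylidene]chromium | COC(c1ccc(Br)cc1)=[Cr](=C=O)(=C=O)(=C=O)(=C=O)=C=O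
F3 | step 2 | tricarbonyl(7-bromo-4-methoxy-2-methylnaphthalen-1-ol)chromium | COc1cc(C)c(O)c2cc(Br)ccc12.O=C=[Cr](=C=O)=C=O
F4 | step 2 | 7-bromo-4-methoxy-2-methylnaphthalen-1-ol | COc1cc(C)c(O)c2cc(Br)ccc12
F5 | step 2 | 7-ethenyl-4-methoxy-2-methylnaphthalen-1-ol | COc1cc(C)c(O)c2cc(C=C)ccc12
F6 | step 2 | 9-{2-[8-(9-borabicyclo[3.3.1]nonan-9-yloxy)-5-methoxy-7-methylnaphthalen-2-yl]ethyl}-9-borabicyclo[3.3.1]nonane | COc1cc(C)c(OB2C3CCCC2CCC3)c2cc(CCB3C4CCCC3CCC4)ccc12
F7 | step 2 | 7-[(3E,7R,8S)-7,8-dihydroxy-4,8,12-trimethyltrideca-3,11-dien-1-yl]-4-methoxy-2-methylnaphthalen-1-ol | O[C@H](CC/C(C)=C/CCc1ccc2c(OC)cc(C)c(O)c2c1)[C@@](C)(O)CCC=C(C)C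
F8 | step 5 | [(2R,3R)-3-methyl-3-(4-methylpent-3-en-1-yl)oxiran-2-yl]methyl methanesulfonate | CS(=O)(=O)OC[C@H]1O[C@]1(C)CCC=C(C)C
F9 | step 5 | (2R,3S)-2,3-dihydroxy-3,7-dimethyloct-6-en-1-yl methanesulfonate | O[C@H](COS(C)(=O)=O)[C@@](C)(O)CCC=C(C)C
F10 | step 5 | (2S)-6-methyl-2-[(2R)-oxiran-2-yl]hept-5-en-2-ol | O1[C@H](C1)[C@@](C)(O)CCC=C(C)C
F11 | step 6 | [(2S,3S)-3-methyl-3-(4-methylpent-3-en-1-yl)oxiran-2-yl]methanol | OC[C@@H]1O[C@@]1(C)CCC=C(C)C
F12 | step 6 | (2S,3S)-3,7-dimethyl-1-(phenylsulfanyl)oct-6-ene-2,3-diol | O[C@H](CSc1ccccc1)[C@@](C)(O)CCC=C(C)C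
F13 | step 6 | [(2S,3S)-2,3-dihydroxy-3,7-dimethyloct-6-en-1-yl](methyl)phenylsulfonium tetrafluoroborate | O[C@H](C[S+](C)c1ccccc1)[C@@](C)(O)CCC=C(C)C.F[B-](F)(F)F
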